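**Retrosynthetic overview**
1. The target is opened at the N5 amide: N1,N10-di-(E)-p-coumaroylspermidine 11 plus the N-succinimidyl ester 2 of p-coumaric acid.
2. Structural feature carrying the strategy: in spermidine numbering N1-C2-C3-C4-N5-C6-C7-C8-C9-N10, C6 of the butane-1,4-diyl bridge is a lone carbon between N5 and the three-carbon chain C7-C8-C9 on N10, so it can be supplied as carbon monoxide 7. Cutting N5–C6 and C6–C7 gives N-allyl amide 4, aminopropyl amide 6 and CO.
3. Amides 4 and 6 come from active ester 2 with allylamine 3 and with excess 1,3-diaminopropane 5; ester 2 comes from p-coumaric acid 1.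
4. No ring is formed anywhere in the route and there are no stereocentres. The three benzene rings and the three (E)-alkenes are carried intact from p-coumaric acid.

Key step: step 4

Assumption: N1 is the nitrogen at the propyl end of spermidine, and all cinnamoyl compounds are handled with exclusion of strong light so that the (E) geometry is held; equivalents and pressures are proposed values.

**Step 1**
Reactants: 1 (E)-p-coumaric acid
Product: 2 N-succinimidyl (E)-3-(4-hydroxyphenyl)prop-2-enoate
Conditions: N-hydroxysuccinimide (1.1 equiv), N,N'-dicyclohexylcarbodiimide (1.1 equiv), THF, 0 °C to rt; urea filtered off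
Reagents that add atoms: N-hydroxysuccinimide, O=C1CCC(=O)N1O
Why: Carbodiimide (Steglich-type) activation gives an O-acylisourea that is intercepted by N-hydroxysuccinimide, a far better nucleophile than the un-ionised phenol, so the active ester should form without phenol protection.

**Step 2**
Reactants: 2 N-succinimidyl (E)-p-coumarate; 3 allylamine
Product: 4 (E)-N-allyl-3-(4-hydroxyphenyl)acrylamide
Conditions: 3 (1.2 equiv), Et3N (1.2 equiv), THF, 0 °C to rt
Reagents that add atoms: none
Why: Aminolysis of an N-hydroxysuccinimide active ester by a primary amine gives the amide, while the phenol and the conjugated alkene are inert under these conditions.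

**Step 3**
Reactants: 2 N-succinimidyl (E)-p-coumarate; 5 1,3-diaminopropane
Product: 6 (E)-N-(3-aminopropyl)-3-(4-hydroxyphenyl)acrylamide
Conditions: 2 added slowly to 5 (10 equiv), THF, 0 °C to rt; excess 5 removed under vacuum, cation-exchange purification
Reagents that add atoms: none
Why: Active-ester aminolysis under slow addition into a large excess of the symmetrical diamine should give mono-acylation on statistical grounds, and the volatile excess diamine is distilled off.

**Step 4**
Reactants: 4 (E)-N-allyl-3-(4-hydroxyphenyl)acrylamide; 6 (E)-N-(3-aminopropyl)-3-(4-hydroxyphenyl)acrylamide; 7 carbon monoxide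
Product: 11 N1,N10-di-(E)-p-coumaroylspermidine, via aldehyde 8 (not isolated), via cyclic hemiaminal 9 (not isolated), via aldimine 10 (not isolated)
Conditions: [Rh(cod)2]BF4 (1 mol%), Xantphos (4 mol%), CO/H2 (1:5, 30 bar), 6 (3 equiv), THF/MeOH (1:1), 85 °C
Reagents that add atoms: none
Why: This is a tandem hydroaminomethylation (hydroformylation, condensation, hydrogenation), the closest known reaction type being the rhodium/diphosphine-catalysed linear hydroaminomethylation of terminal alkenes and N-allyl amides with primary amines: the rhodium hydride adds to the allyl group of 4 in the anti-Markovnikov sense, CO inserts and hydrogenolysis releases aldehyde 8, whose carbonyl carbon is C6 and whose new C–C bond is C6–C7. Aldehyde 8 rests reversibly as the five-membered N-acyl hemiaminal 9, but the open form is drained by condensation with the primary amine of 6 to aldimine 10 (N5=C6), which the same catalyst hydrogenates to 11. No ring is closed in the product and no stereocentre is created; the two (E)-cinnamoyl alkenes are spectators. Linear over branched regioselectivity is secured by the wide bite angle of Xantphos. Chemoselectivity rests on the substrate: the monosubstituted allyl alkene is hydroformylated far faster than the 1,2-disubstituted, aryl- and carbonyl-conjugated cinnamoyl alkenes, which under CO are also poor hydrogenation substrates, whereas the polarised C=N of 10 is reduced with help from the protic medium (MeOH and the phenols). The threefold excess of 6, recovered afterwards, should keep the new secondary amine N5 from a second alkylation.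

**Step 5**
Reactants: 11 N1,N10-di-(E)-p-coumaroylspermidine; 2 N-succinimidyl (E)-p-coumarate
Product: 12 N1,N5,N10-tri-(E)-p-coumaroylspermidine
Conditions: 2 (1.2 equiv), Et3N (2 equiv), DMF, rt to 40 °C
Reagents that add atoms: none
Why: Aminolysis of the active ester by N5, the only basic nitrogen left, should be chemoselective because un-ionised phenols are much weaker nucleophiles towards N-hydroxysuccinimide esters than a dialkylamine.

**Compound list**
1 | (E)-p-coumaric acid | O=C(O)/C=C/c1ccc(O)cc1 | starting material
2 | N-succinimidyl (E)-3-(4-hydroxyphenyl)prop-2-enoate | O=C(/C=C/c1ccc(O)cc1)ON1C(=O)CCC1=O | intermediate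
3 | allylamine | C=CCN | starting material
4 | (E)-N-allyl-3-(4-hydroxyphenyl)acrylamide | C=CCNC(=O)/C=C/c1ccc(O)cc1 | intermediate
5 | 1,3-diaminopropane | NCCCN | starting material
6 | (E)-N-(3-aminopropyl)-3-(4-hydroxyphenyl)acrylamide | NCCCNC(=O)/C=C/c1ccc(O)cc1 | intermediate
7 | carbon monoxide | [C-]#[O+] | starting material
8 | (E)-3-(4-hydroxyphenyl)-N-(4-oxobutyl)acrylamide (aldehyde, not isolated) | O=CCCCNC(=O)/C=C/c1ccc(O)cc1 | intermediate
9 | (E)-1-(2-hydroxypyrrolidin-1-yl)-3-(4-hydroxyphenyl)prop-2-en-1-one (racemic cyclic hemiaminal, not isolated) | O=C(/C=C/c1ccc(O)cc1)N1CCCC1O | intermediate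
10 | aldimine from 8 and 6, N5=C6 (not isolated) | O=C(/C=C/c1ccc(O)cc1)NCCCC=NCCCNC(=O)/C=C/c1ccc(O)cc1 | intermediate
11 | N1,N10-di-(E)-p-coumaroylspermidine | O=C(/C=C/c1ccc(O)cc1)NCCCCNCCCNC(=O)/C=C/c1ccc(O)cc1 | intermediate
12 | N1,N5,N10-tri-(E)-p-coumaroylspermidine | O=C(/C=C/c1ccc(O)cc1)NCCCCN(CCCNC(=O)/C=C/c1ccc(O)cc1)C(=O)/C=C/c1ccc(O)cc1 | target

**Step count**
Total steps: 5. Longest linear sequence: 4 steps (1 → 2 → 4 or 6 → 11 → 12).

**Steps most likely to fail**

1. Step 4. Hydrogenation of aldimine 10 may need hydrogen pressures at which reduction of the conjugated cinnamoyl alkenes sets in. The aldehyde may also stay parked as hemiaminal 9 and lose water to an enamide instead of condensing, N5 may be alkylated a second time, or some branched hydroformylation may occur. Fallback: the CO-based construction of the bridge is given up and the intact triamine is used. It sets out from active ester 2, which is added (2.0 equiv) at −20 °C to commercial spermidine (NCCCCNCCCN) in THF/MeOH. The two primary amines should be acylated faster than the more hindered secondary N5, and mono- and tri-acylated material is removed by chromatography. It comes back to the route at 11. This fallback makes no compound outside the list (F0).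

2. Step 5. Acylation of the hindered secondary amine by the conjugated, weakly electrophilic active ester may be sluggish, and forcing it may bring competing O-acylation of the phenols. Fallback: a phenol-protected acid chloride is used instead, followed by deprotection. It sets out from 11, with the acyl donor made from 1.
   - Acid 1 is acetylated (Ac2O, pyridine, then aqueous work-up) to (E)-4-acetoxycinnamic acid F1.
   - Oxalyl chloride with catalytic DMF in CH2Cl2 converts it to (E)-4-acetoxycinnamoyl chloride F2.
   - Under Schotten–Baumann conditions (aqueous NaHCO3/THF, 0 °C), F2 acylates N5 of 11 to give N5-[(E)-4-acetoxycinnamoyl]-N1,N10-di-(E)-p-coumaroylspermidine F3.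
   - Methanolysis with catalytic K2CO3 in MeOH at rt removes the aryl acetate, and any aryl ester formed on the phenols, and comes back to the route at 12.

3. Step 3. Double acylation of the diamine and losses during isolation of the polar, amphoteric aminophenol may erode the supply of 6. Fallback: a mono-protected diamine replaces the statistical acylation. It sets out from 2.
   - Ester 2 reacts with commercial tert-butyl N-(3-aminopropyl)carbamate (Et3N, THF, rt) to give tert-butyl N-[3-[[(E)-3-(4-hydroxyphenyl)prop-2-enoyl]amino]propyl]carbamate F4.
   - HCl in dioxane (4 M, rt) removes the carbamate to give the hydrochloride of 6 F5.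
   - One equivalent of NaOMe in MeOH liberates the free base and comes back to the route at 6.

**Further compounds**
F0 | step 4 | none | none
F1 | step 5 | (E)-4-acetoxycinnamic acid | CC(=O)Oc1ccc(/C=C/C(=O)O)cc1
F2 | step 5 | (E)-4-acetoxycinnamoyl chloride | CC(=O)Oc1ccc(/C=C/C(=O)Cl)cc1
F3 | step 5 | N5-[(E)-4-acetoxycinnamoyl]-N1,N10-di-(E)-p-coumaroylspermidine | CC(=O)Oc1ccc(/C=C/C(=O)N(CCCCNC(=O)/C=C/c2ccc(O)cc2)CCCNC(=O)/C=C/c2ccc(O)cc2)cc1
F4 | step 3 | tert-butyl N-[3-[[(E)-3-(4-hydroxyphenyl)prop-2-enoyl]amino]propyl]carbamate | CC(C)(C)OC(=O)NCCCNC(=O)/C=C/c1ccc(O)cc1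
F5 | step 3 | hydrochloride of 6 | Cl.NCCCNC(=O)/C=C/c1ccc(O)cc1
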